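Compound numbers are fixed in the compound list after the steps and are used throughout. Decalin numbering: C1 (acyl), C2 (CH3), C3=C4, C4a (OH), C5, C6 (CO2H), C7, C8 (CH3), C8a; ring A is the cyclohexene, ring B the cyclohexane. β is the face that carries H8a (and the C4a hydroxyl of the target), α the opposite face. The same atom labels are used for the monocyclic and open-chain precursors.

## Analysis of the target

Target 41 is a cis-fused octahydronaphthalene whose C1 carries a ketone that links it to a maleimide. The neighbouring maleimide carbon bears an (S)-oct-1-en-3-yl group. The bicycle holds six stereocentres, (1S,2R,4aR,6R,8S,8aR): the C1 acyl group, the C4a hydroxyl and H8a are all β, while the C2 methyl, the C6 carboxyl and the C8 methyl are α. Seen from ring B, the C4a–C4 bond, the C6 carboxyl and the C8 methyl are therefore 1,3,5-cis. The sensitive groups are the tertiary allylic alcohol at C4a (ionises in acid), the 3-acylmaleimide (Michael acceptor), and the side-chain stereocentre, which is allylic and γ to the maleimide carbonyls and is lost with base. The difficulty lies in placing an oxygen with defined configuration on the ring-fusion carbon next to an alkene, and in joining a base-labile maleimide to a hindered C1 carbonyl. The strategy rests on one feature: the C4a oxygen and the C1 acyl carbon are cis and 1,3-related through C8a on ring A. The oxygen can therefore come from a C1 carboxylic acid, delivered to C4a of a C3=C4/C4a=C5 diene as a γ-lactone that bridges C1 and C4a. That lactone also stores the carbinol in protected form and marks the C1 carbonyl for the fragment union.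

## Retrosynthetic reasoning

**41 to 39.** The maleimide C=C is made last, by selenoxide elimination from the acylsuccinimide 39 through selenide 40. Before that step the side-chain stereocentre sits beside an sp3 ring carbon and is not acidic, so the labile chromophore never meets base or a deprotection.

**39 to 36.** The C6 carboxyl and the C1 ketone are both reached by oxidation (38, then 39) of triol 37, itself the desilylated form of 36. C6 is carried as a silyl-protected hydroxymethyl group for four reasons. An ester at C6 would put an acidic hydrogen beside the C5 acyloxy group in 19. It would become a vinylogous, epimerisable centre once C4a=C5 exists. It would offer a second internal nucleophile during the halocyclisation. And it would need acid for its release next to the tertiary allylic alcohol.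

**36 to 28 + 35.** The bond between the C1 carbinol carbon and the imide ring is cut. Forward, the enolate of succinimide 35 adds to the aldehyde that lactol 28 releases. This is the only bond whose formation uses the carbonyl marked by the lactone, and it leaves the side-chain stereocentre untouched.

**28 to 25 (key disconnection).** Lactol 28 comes from lactone 27 by partial hydride reduction, 27 from iodolactone 26 by radical dehalogenation. The C4a–O bond of 26 is cut to give diene acid 25. Forward, the C1 carboxylate must open an iodonium ion on C4a=C5 at C4a, from the β face, and leave C3=C4 alone.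

**25 to 22.** C1 is set by equilibration of ester 23 to 24, because the β-ester is trans to both neighbours. The C3=C4 bond is cut to give the bis-vinyl compound 22; forward this is a ring-closing metathesis.

**22 to 12 + 18.** The C1–C8a bond is cut. Forward, an Ireland–Claisen rearrangement of ester 19 transfers the C5–O configuration to C8a and shifts the ring alkene to C4a=C5. One reaction thus gives the C1–C8a bond, the H8a configuration and the diene.

**12 to 1, 4 and 7.** The C4a=C8a bond and the vinyl group of 12 come from enyne metathesis of 11. The C5–C6 bond of 11 comes from an Evans syn aldol of imide 6 with ynal 7 (giving 8, then 10), which fixes C5 and C6. C8 is taken from the chiral pool (1, through 3).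

**18 and 35 to 13, 29, 15 and 32.** Both allylic stereocentres (C2 in 18, the side-chain centre in 35) are cut at the bond to a malonate carbon. Forward, iridium-catalysed allylic alkylation of carbonates 14 and 30 with 15 gives 16 and 31. Compound 31 is turned into the imide with 32 (via 34).

## Alternatives that were turned down

**Alternative 1:** Ring A is opened at C1–C8a. Bromomalonate A2 has a Z-configured C3=C4 alkene that links the malonate carbon (with the C2 methyl in place) to the C4a carbinol of a ring B cyclohexene (C8a=C8). With Bu3SnH and an initiator the malonyl radical should add 6-exo to C8a, and the tertiary C8 radical should take hydrogen to give diester A1.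
- For it: the carbinol comes from a plain carbonyl addition, the electrophilic radical suits the electron-rich alkene, the tether makes the cis fusion natural, and C6 can remain an ester. On the carbinol it is stronger than the chosen plan, whose lactonisation has to overcome ring strain.
- Against it: C8 is set by hydrogen-atom transfer with nothing to fix the face. C1 emerges as a geminal diester, so one carboxyl must be removed and C1 set later beside a free tertiary allylic alcohol. A2 is itself a multi-step target, and 1,5-hydrogen shift or simple reduction competes with closure onto a trisubstituted alkene.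
- In exchange, the chosen route fixes C8a, C8, C6 and C2 by chirality transfer or an auxiliary before the bicycle exists, and the lactone leaves C1 ready for the union.

**Alternative 2:** Ring B is cut at C8a–C8 and C4a–C5. The cross-conjugated lithium enolate of ring A enone A4 (LiN(iPr)2, deprotonation at C8a) would add to enone A5. The resulting methyl ketone enolate would then close onto the C4a carbonyl to give ketol A3 in one flask.
- For it: two C–C bonds, ring B and the carbinol in one operation from simple pieces, with the cis fusion favoured by the aldol closure. In step economy it is clearly better than the chosen route.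
- Against it: A3 has a ketone at C6 where the target has CH–CO2H, so a one-carbon homologation and a new, uncontrolled stereocentre must follow. The carbinol is β to that ketone and is exposed to dehydration or retro-aldol during the homologation. The C8 configuration depends on the Michael transition state.
- The chosen route brings C6 with its carboxyl carbon and configuration from an auxiliary aldol and never places the carbinol β to a carbonyl.

**Alternative 3:** The maleimide is taken apart into an alkyne, an isocyanate and CO. Ynone A7 would be heated with trimethylsilyl isocyanate A8 under CO with Ru3(CO)12, forming both ring C–C(O) bonds and one N–C(O) bond to give maleimide A6.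
- For it: it is convergent, and the maleimide appears at the right oxidation level. It would replace the aldol, two oxidations and the selenoxide elimination of the chosen end game, so on end-game step count it is stronger.
- Against it: it leaves the real problem, the ring-fusion carbinol, unsolved, since A7 needs the same decalin. The reaction runs hot under CO. A7 has a propargylic hydrogen that is also allylic (racemisation through an allene), a 1,4-enyne unit open to other carbonylative paths, and a hindered ynone.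
- The chosen route offers a solution for the carbinol and a mild, stepwise end game in which the side-chain centre stays non-acidic until the last step.

Key step: step 14

**Assumptions (remarks on the chemistry).**
- The C6 carboxyl is carried as its triisopropylsilyl-protected hydroxymethyl precursor through the key step.
- Lactol 28 is taken to equilibrate with its open hydroxy aldehyde.
- The ligand enantiomers in steps 8 and 18 are assigned on the assumption that one ligand enantiomer delivers malonate to the same enantioface of both E-allyl carbonates; the mirror-image ligands would be used if the sense were the opposite.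

## Route

Step 1
Reactants: 1 (S)-3,7-dimethylocta-1,6-diene
Product: 3 (S)-4-methylhex-5-enoic acid, via (S)-4-methylhex-5-enal 2 (not isolated)
Conditions: O3 (1.0 equiv, Sudan red 7B end point), CH2Cl2/MeOH, −78 °C; Me2S; then NaClO2, NaH2PO4, 2-methyl-2-butene, tBuOH/H2O, 0 °C to rt
Reagents that add atoms: ozone, [O-][O+]=O; sodium chlorite, [Na+].[O-]Cl=O
Why: Ozonolysis is chemoselective for the electron-rich trisubstituted alkene over the vinyl group, and Pinnick oxidation of the aldehyde leaves the alkene and the C8 stereocentre, which comes unchanged from the chiral pool, untouched.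

Step 2
Reactants: 3 (S)-4-methylhex-5-enoic acid; 4 (R)-4-benzyl-1,3-oxazolidin-2-one
Product: 6 (R)-4-benzyl-3-[(S)-4-methylhex-5-enoyl]-1,3-oxazolidin-2-one, via mixed pivalic anhydride 5 (not isolated)
Conditions: tBuCOCl, Et3N, THF, −20 °C; then LiCl, 4, −20 °C to rt
Reagents that add atoms: none
Why: N-Acylation of an Evans oxazolidinone through the mixed pivalic anhydride; the lithium-activated oxazolidinone attacks the less hindered carbonyl, and no stereocentre is involved.

Step 3
Reactants: 6 (R)-4-benzyl-3-[(S)-4-methylhex-5-enoyl]-1,3-oxazolidin-2-one; 7 3-(trimethylsilyl)prop-2-ynal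
Product: 8 (R)-4-benzyl-3-{(2R,4S)-2-[(1R)-1-hydroxy-3-(trimethylsilyl)prop-2-yn-1-yl]-4-methylhex-5-enoyl}-1,3-oxazolidin-2-one
Conditions: Bu2BOTf, iPr2NEt, CH2Cl2, −78 to 0 °C; 7, −78 to 0 °C; pH 7 phosphate buffer, MeOH, H2O2, 0 °C
Reagents that add atoms: none
Why: Evans boron aldol: the Z-boron enolate reacts through a chair Zimmerman–Traxler transition state on the enolate face away from the benzyl group and gives the syn adduct. With the (R)-auxiliary this is the 2R,1'R isomer, which sets C6 and C5 so that the C5 oxygen and the C6 carbon substituent are cis on the future ring B.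

Step 4
Reactants: 8 (R)-4-benzyl-3-{(2R,4S)-2-[(1R)-1-hydroxy-3-(trimethylsilyl)prop-2-yn-1-yl]-4-methylhex-5-enoyl}-1,3-oxazolidin-2-one
Product: 10 (2S,3R)-2-[(2S)-2-methylbut-3-en-1-yl]pent-4-yne-1,3-diol, via C-silylated diol 9 (not isolated)
Conditions: LiBH4, MeOH (1 equiv), Et2O, 0 °C; then K2CO3, MeOH, rt
Reagents that add atoms: none
Why: Reductive removal of the auxiliary (the exocyclic imide carbonyl is the most electrophilic one) gives the primary alcohol, and methanolysis cleaves the alkynyl C–Si bond; neither stage touches a stereocentre.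

Step 5
Reactants: 10 (2S,3R)-2-[(2S)-2-methylbut-3-en-1-yl]pent-4-yne-1,3-diol
Product: 11 (3R,4S)-4-[(2S)-2-methylbut-3-en-1-yl]-5-[(triisopropylsilyl)oxy]pent-1-yn-3-ol
Conditions: iPr3SiCl, imidazole, CH2Cl2, 0 °C
Reagents that add atoms: triisopropylsilyl chloride, CC(C)[Si](Cl)(C(C)C)C(C)C
Why: Silylation with a bulky chlorosilane is selective for the primary over the secondary propargylic hydroxyl, and the silyl ether withstands every base and hydride used later.

Step 6
Reactants: 11 (3R,4S)-4-[(2S)-2-methylbut-3-en-1-yl]-5-[(triisopropylsilyl)oxy]pent-1-yn-3-ol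
Product: 12 (1R,4S,6S)-2-ethenyl-4-methyl-6-{[(triisopropylsilyl)oxy]methyl}cyclohex-2-en-1-ol
Conditions: second-generation Grubbs catalyst (5 mol%), ethylene (1 atm), CH2Cl2, 40 °C
Reagents that add atoms: none
Why: Ring-closing enyne metathesis in the exo mode: the alkylidene formed at the vinyl group adds to the terminal alkyne, closes ring B with the C4a=C8a bond and leaves the vinyl group on C4a. Ethylene keeps the catalyst turning over and no stereocentre is touched.

Step 7
Reactants: 13 (E)-but-2-en-1-ol
Product: 14 (E)-but-2-en-1-yl methyl carbonate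
Conditions: ClCO2Me, pyridine, CH2Cl2, 0 °C
Reagents that add atoms: methyl chloroformate, COC(=O)Cl
Why: O-Acylation of a primary allylic alcohol; the carbonate is the leaving group that releases methoxide as internal base in the next step.

Step 8
Reactants: 14 (E)-but-2-en-1-yl methyl carbonate; 15 dimethyl propanedioate
Product: 16 dimethyl 2-[(2R)-but-3-en-2-yl]propanedioate
Conditions: [Ir(cod)Cl]2 (2 mol%), (Sa,S,S)-N,N-bis(1-phenylethyl)dinaphtho[2,1-d:1',2'-f][1,3,2]dioxaphosphepin-4-amine (4 mol%), 1,5,7-triazabicyclo[4.4.0]dec-5-ene (8 mol%), THF, rt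
Reagents that add atoms: none
Why: Iridium-catalysed asymmetric allylic alkylation: the phosphoramidite-ligated allyl complex is attacked at the substituted terminus (branched product), and the ligand decides the enantioface, setting the future C2.

Step 9
Reactants: 16 dimethyl 2-[(2R)-but-3-en-2-yl]propanedioate
Product: 18 (S)-3-methylpent-4-enoic acid, via substituted malonic acid 17 (not isolated)
Conditions: KOH, MeOH/H2O, 70 °C; HCl; then neat, 140 °C
Reagents that add atoms: water, O
Why: Saponification and thermal decarboxylation of the malonic acid; the stereocentre is β to the carboxyl and cannot epimerise (the descriptor changes only through the priority rules).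

Step 10
Reactants: 12 (1R,4S,6S)-2-ethenyl-4-methyl-6-{[(triisopropylsilyl)oxy]methyl}cyclohex-2-en-1-ol; 18 (S)-3-methylpent-4-enoic acid
Product: 19 (1R,4S,6S)-2-ethenyl-4-methyl-6-{[(triisopropylsilyl)oxy]methyl}cyclohex-2-en-1-yl (3S)-3-methylpent-4-enoate
Conditions: EDC·HCl, DMAP, CH2Cl2, 0 °C to rt
Reagents that add atoms: none
Why: Carbodiimide/DMAP (Steglich) esterification with retention at C5; the acid has no α-stereocentre that could be lost.

Step 11
Reactants: 19 (1R,4S,6S)-2-ethenyl-4-methyl-6-{[(triisopropylsilyl)oxy]methyl}cyclohex-2-en-1-yl (3S)-3-methylpent-4-enoate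
Product: 22 methyl (3R)-2-[(1R,4R,6S)-2-ethenyl-6-methyl-4-{[(triisopropylsilyl)oxy]methyl}cyclohex-2-en-1-yl]-3-methylpent-4-enoate (both C2 epimers), via trimethylsilyl ketene acetal 20 (not isolated), via rearranged carboxylic acid 21 (not isolated)
Conditions: LiN(iPr)2, Me3SiCl/Et3N, THF, −78 °C to rt, then 60 °C; 1 M HCl; then Me3SiCHN2, toluene/MeOH, 0 °C
Reagents that add atoms: (trimethylsilyl)diazomethane, C[Si](C)(C)C=[N+]=[N-]
Why: Ireland–Claisen rearrangement: the [3,3] shift is suprafacial on the ring, so the C1–C8a bond forms on the α-face that the C5 oxygen leaves (H8a becomes β), and the ring alkene moves to C4a=C5 to give the 1-vinylcyclohexene. C1 forms as a chair/boat-dependent mixture that is corrected in step 13, and the acid is methylated for that purpose.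

Step 12
Reactants: 22 methyl (3R)-2-[(1R,4R,6S)-2-ethenyl-6-methyl-4-{[(triisopropylsilyl)oxy]methyl}cyclohex-2-en-1-yl]-3-methylpent-4-enoate
Product: 23 methyl (2R,6R,8S,8aR)-2,8-dimethyl-6-{[(triisopropylsilyl)oxy]methyl}-1,2,6,7,8,8a-hexahydronaphthalene-1-carboxylate (both C1 epimers)
Conditions: second-generation Grubbs catalyst (5 mol%), CH2Cl2, 40 °C
Reagents that add atoms: none
Why: Ring-closing metathesis between the two monosubstituted vinyl groups closes ring A as the cis C3=C4 alkene; the trisubstituted C4a=C5 bond does not take part, so the conjugated diene results.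

Step 13
Reactants: 23 methyl (2R,6R,8S,8aR)-2,8-dimethyl-6-{[(triisopropylsilyl)oxy]methyl}-1,2,6,7,8,8a-hexahydronaphthalene-1-carboxylate
Product: 25 (1S,2R,6R,8S,8aR)-2,8-dimethyl-6-{[(triisopropylsilyl)oxy]methyl}-1,2,6,7,8,8a-hexahydronaphthalene-1-carboxylic acid, via (1S)-methyl ester 24 (not isolated)
Conditions: NaOMe, MeOH, 65 °C; then LiOH, THF/H2O, 65 °C; H3O+
Reagents that add atoms: water, O
Why: Base equilibration of an ester α-centre followed by saponification. The β-ester is trans to both the C2 methyl and the C8a–C8 bond and pseudo-equatorial on the ring A envelope, so C1 should settle in the 1S configuration under thermodynamic control; C1–H is the only acidic hydrogen.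

Step 14
Reactants: 25 (1S,2R,6R,8S,8aR)-2,8-dimethyl-6-{[(triisopropylsilyl)oxy]methyl}-1,2,6,7,8,8a-hexahydronaphthalene-1-carboxylic acid
Product: 26 (1S,2R,4aR,5R,6S,8S,8aR)-4a-hydroxy-5-iodo-2,8-dimethyl-6-{[(triisopropylsilyl)oxy]methyl}-1,2,4a,5,6,7,8,8a-octahydronaphthalene-1-carboxylic acid 1,4a-lactone
Conditions: I2 (3 equiv), NaHCO3 (solid, 6 equiv), 4 Å molecular sieves, MeCN, 0 °C to rt, dark; Na2S2O3 (aq.)
Reagents that add atoms: iodine, II
Why: Iodine adds reversibly to the more substituted, more electron-rich alkene C4a=C5 on the α-face, and the C1 carboxylate opens the iodonium ion at C4a, which is tertiary and allylic to C3=C4 and carries most of the positive charge. The closest known reaction is the iodolactonisation of a γ,δ-unsaturated acid, run here in the 1,2-mode on a conjugated diene. The closure is 5-exo-trig on C4a=C5 and gives a γ-lactone that bridges C1 and C4a across ring A (a 6-oxabicyclo[3.2.1]oct-2-en-7-one unit). At C4a the C–O bond can form only on the face on which the C1 carboxyl stands, the β-face, which is also the face of H8a, so the ring fusion becomes cis. At C5 iodine ends anti to the new oxygen (α) because the carboxylate enters opposite to iodine; this centre is removed in step 15. The step needs attack at C4a and not at the vinylogous carbon C3, and activation of C4a=C5 and not of C3=C4; the higher nucleophilicity of the trisubstituted alkene, the tertiary iodonium-bearing terminus and kinetic conditions (solid NaHCO3) serve this. Water is excluded so that the tethered carboxylate is the only nucleophile that can take the cation irreversibly, since ring A has to reach the conformer with an axial carboxyl while C4a pyramidalises and the closure is therefore slower than usual.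

Step 15
Reactants: 26 (1S,2R,4aR,5R,6S,8S,8aR)-4a-hydroxy-5-iodo-2,8-dimethyl-6-{[(triisopropylsilyl)oxy]methyl}-1,2,4a,5,6,7,8,8a-octahydronaphthalene-1-carboxylic acid 1,4a-lactone
Product: 27 (1S,2R,4aR,6R,8S,8aR)-4a-hydroxy-2,8-dimethyl-6-{[(triisopropylsilyl)oxy]methyl}-1,2,4a,5,6,7,8,8a-octahydronaphthalene-1-carboxylic acid 1,4a-lactone
Conditions: Bu3SnH (3 equiv, 0.5 M), Et3B (0.2 equiv), air, toluene, 0 °C
Reagents that add atoms: none
Why: Radical chain dehalogenation: the secondary C5 radical takes hydrogen from the stannane, and β-acyloxy radicals do not fragment at a useful rate. The high stannane concentration and low temperature make hydrogen transfer faster than any rearrangement through the homoallylic C3=C4 bond.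

Step 16
Reactants: 27 (1S,2R,4aR,6R,8S,8aR)-4a-hydroxy-2,8-dimethyl-6-{[(triisopropylsilyl)oxy]methyl}-1,2,4a,5,6,7,8,8a-octahydronaphthalene-1-carboxylic acid 1,4a-lactone
Product: 28 (1S,2R,4aR,6R,8S,8aR)-4a-hydroxy-2,8-dimethyl-6-{[(triisopropylsilyl)oxy]methyl}-1,2,4a,5,6,7,8,8a-octahydronaphthalene-1-carbaldehyde as its cyclic 1,4a-hemiacetal (both anomers)
Conditions: iBu2AlH (1.2 equiv), CH2Cl2, −78 °C; KNaC4H4O6 (aq.)
Reagents that add atoms: none
Why: Partial reduction of a lactone to the lactol: the aluminium hemiacetal is stable at −78 °C and collapses only on work-up. C1 is a bridgehead in 27 and cannot enolise, and the anomeric centre is removed in step 23.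

Step 17
Reactants: 29 (E)-oct-2-en-1-ol
Product: 30 methyl (E)-oct-2-en-1-yl carbonate
Conditions: ClCO2Me, pyridine, CH2Cl2, 0 °C
Reagents that add atoms: methyl chloroformate, COC(=O)Cl
Why: O-Acylation of a primary allylic alcohol, as in step 7.

Step 18
Reactants: 30 methyl (E)-oct-2-en-1-yl carbonate; 15 dimethyl propanedioate
Product: 31 dimethyl 2-[(3S)-oct-1-en-3-yl]propanedioate
Conditions: [Ir(cod)Cl]2 (2 mol%), (Ra,R,R)-N,N-bis(1-phenylethyl)dinaphtho[2,1-d:1',2'-f][1,3,2]dioxaphosphepin-4-amine (4 mol%), 1,5,7-triazabicyclo[4.4.0]dec-5-ene (8 mol%), THF, rt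
Reagents that add atoms: none
Why: Iridium-catalysed asymmetric allylic alkylation as in step 8 with the mirror-image ligand; branched attack sets the side-chain stereocentre of the target.

Step 19
Reactants: 31 dimethyl 2-[(3S)-oct-1-en-3-yl]propanedioate; 32 2-iodoacetamide
Product: 34 methyl 3-[(3S)-oct-1-en-3-yl]-2,5-dioxopyrrolidine-3-carboxylate (both C3 epimers), via alkylated malonate amide 33 (not isolated)
Conditions: NaH, DMF, 0 °C; 32, rt; then NaOMe, MeOH, 60 °C; AcOH
Reagents that add atoms: none
Why: Malonate C-alkylation with a reactive primary iodide, then base-induced attack of the amide nitrogen on a neighbouring ester closes the five-membered imide. The allylic stereocentre carries no acidic hydrogen, and the new quaternary centre is removed later.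

Step 20
Reactants: 34 methyl 3-[(3S)-oct-1-en-3-yl]-2,5-dioxopyrrolidine-3-carboxylate
Product: 35 3-[(3S)-oct-1-en-3-yl]pyrrolidine-2,5-dione (both C3 epimers)
Conditions: LiCl, DMSO, H2O, 140 °C
Reagents that add atoms: none
Why: Krapcho dealkoxycarbonylation: chloride demethylates the ester and the carboxylate loses CO2 to an imide-stabilised anion; the ring C3 centre is a mixture and later becomes sp2.

Step 21
Reactants: 28 (1S,2R,4aR,6R,8S,8aR)-4a-hydroxy-2,8-dimethyl-6-{[(triisopropylsilyl)oxy]methyl}-1,2,4a,5,6,7,8,8a-octahydronaphthalene-1-carbaldehyde as its cyclic 1,4a-hemiacetal; 35 3-[(3S)-oct-1-en-3-yl]pyrrolidine-2,5-dione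
Product: 36 3-{hydroxy[(1S,2R,4aR,6R,8S,8aR)-4a-hydroxy-2,8-dimethyl-6-{[(triisopropylsilyl)oxy]methyl}-1,2,4a,5,6,7,8,8a-octahydronaphthalen-1-yl]methyl}-4-[(3S)-oct-1-en-3-yl]pyrrolidine-2,5-dione (mixture at the carbinol and the two imide ring carbons)
Conditions: 35 (2.0 equiv), LiN(iPr)2 (4.0 equiv), THF, −78 to −20 °C; 28 pretreated with LiN(SiMe3)2 (1.0 equiv), THF, −78 °C; −78 to −20 °C; AcOH, −78 °C
Reagents that add atoms: none
Why: Aldol addition of an imide enolate to a lactol: the N,C-dilithio derivative of 35 forms by kinetic deprotonation of the unsubstituted ring CH2 and adds to the aldehyde released from the lithium lactolate. The side-chain stereocentre is not acidic, and the three new centres are removed in steps 23 and 25.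

Step 22
Reactants: 36 3-{hydroxy[(1S,2R,4aR,6R,8S,8aR)-4a-hydroxy-2,8-dimethyl-6-{[(triisopropylsilyl)oxy]methyl}-1,2,4a,5,6,7,8,8a-octahydronaphthalen-1-yl]methyl}-4-[(3S)-oct-1-en-3-yl]pyrrolidine-2,5-dione
Product: 37 3-{hydroxy[(1S,2R,4aR,6R,8S,8aR)-4a-hydroxy-6-(hydroxymethyl)-2,8-dimethyl-1,2,4a,5,6,7,8,8a-octahydronaphthalen-1-yl]methyl}-4-[(3S)-oct-1-en-3-yl]pyrrolidine-2,5-dione
Conditions: HF·pyridine, pyridine, THF, 0 °C to rt
Reagents that add atoms: none
Why: Fluoride cleavage of the silyl ether under pyridine-buffered conditions, which spare the tertiary allylic alcohol and do not provoke retro-aldol of the β-hydroxy imide.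

Step 23
Reactants: 37 3-{hydroxy[(1S,2R,4aR,6R,8S,8aR)-4a-hydroxy-6-(hydroxymethyl)-2,8-dimethyl-1,2,4a,5,6,7,8,8a-octahydronaphthalen-1-yl]methyl}-4-[(3S)-oct-1-en-3-yl]pyrrolidine-2,5-dione
Product: 38 (1S,2R,4aR,6R,8S,8aR)-1-({2,5-dioxo-4-[(3S)-oct-1-en-3-yl]pyrrolidin-3-yl}carbonyl)-4a-hydroxy-2,8-dimethyl-1,2,4a,5,6,7,8,8a-octahydronaphthalene-6-carbaldehyde
Conditions: Dess–Martin periodinane (3 equiv), NaHCO3, CH2Cl2, 0 °C to rt
Reagents that add atoms: none
Why: Dess–Martin oxidation takes the primary alcohol to the aldehyde and the secondary one to the ketone in one operation. The tertiary alcohol cannot be oxidised, and the buffered, non-basic medium leaves C1 and C6 in their equatorial configurations.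

Step 24
Reactants: 38 (1S,2R,4aR,6R,8S,8aR)-1-({2,5-dioxo-4-[(3S)-oct-1-en-3-yl]pyrrolidin-3-yl}carbonyl)-4a-hydroxy-2,8-dimethyl-1,2,4a,5,6,7,8,8a-octahydronaphthalene-6-carbaldehyde
Product: 39 (1S,2R,4aR,6R,8S,8aR)-1-({2,5-dioxo-4-[(3S)-oct-1-en-3-yl]pyrrolidin-3-yl}carbonyl)-4a-hydroxy-2,8-dimethyl-1,2,4a,5,6,7,8,8a-octahydronaphthalene-6-carboxylic acid
Conditions: NaClO2, NaH2PO4, 2-methyl-2-butene, tBuOH/H2O, 0 °C to rt
Reagents that add atoms: sodium chlorite, [Na+].[O-]Cl=O
Why: Pinnick oxidation of the aldehyde at pH 3 to 4; the alkene scavenger removes hypochlorite before it can chlorinate the acidic methine or the alkenes.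

Step 25
Reactants: 39 (1S,2R,4aR,6R,8S,8aR)-1-({2,5-dioxo-4-[(3S)-oct-1-en-3-yl]pyrrolidin-3-yl}carbonyl)-4a-hydroxy-2,8-dimethyl-1,2,4a,5,6,7,8,8a-octahydronaphthalene-6-carboxylic acid
Product: 41 (1S,2R,4aR,6R,8S,8aR)-1-({2,5-dioxo-4-[(3S)-oct-1-en-3-yl]-2,5-dihydro-1H-pyrrol-3-yl}carbonyl)-4a-hydroxy-2,8-dimethyl-1,2,4a,5,6,7,8,8a-octahydronaphthalene-6-carboxylic acid, via α-phenylselanyl diketone 40 (not isolated)
Conditions: PhSeCl, pyridine, CH2Cl2, 0 °C; aq. HCl wash; then H2O2 (30%), CH2Cl2, 0 °C
Reagents that add atoms: none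
Why: Selenoxide dehydrogenation of a 1,3-dicarbonyl compound: the enol of the keto imide is selenenylated at the carbon between the two carbonyls, trans to the octenyl group. The selenoxide then eliminates syn with the only β-hydrogen, on the ring carbon that bears the octenyl group, which forms the maleimide C=C without base.

## Compound list

1 | (S)-3,7-dimethylocta-1,6-diene | C=C[C@@H](C)CCC=C(C)C | starting material
2 | (S)-4-methylhex-5-enal | C=C[C@@H](C)CCC=O | intermediate
3 | (S)-4-methylhex-5-enoic acid | C=C[C@@H](C)CCC(=O)O | intermediate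
4 | (R)-4-benzyl-1,3-oxazolidin-2-one | O=C1N[C@H](Cc2ccccc2)CO1 | starting material
5 | (S)-4-methylhex-5-enoic pivalic anhydride | C=C[C@@H](C)CCC(=O)OC(=O)C(C)(C)C | intermediate
6 | (R)-4-benzyl-3-[(S)-4-methylhex-5-enoyl]-1,3-oxazolidin-2-one | C=C[C@@H](C)CCC(=O)N1C(=O)OC[C@H]1Cc1ccccc1 | intermediate
7 | 3-(trimethylsilyl)prop-2-ynal | C[Si](C)(C)C#CC=O | starting material
8 | (R)-4-benzyl-3-{(2R,4S)-2-[(1R)-1-hydroxy-3-(trimethylsilyl)prop-2-yn-1-yl]-4-methylhex-5-enoyl}-1,3-oxazolidin-2-one | C[Si](C)(C)C#C[C@H](O)[C@@H](C[C@H](C)C=C)C(=O)N1C(=O)OC[C@H]1Cc1ccccc1 | intermediate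
9 | (2S,3R)-2-[(2S)-2-methylbut-3-en-1-yl]-5-(trimethylsilyl)pent-4-yne-1,3-diol | C[Si](C)(C)C#C[C@H](O)[C@H](CO)C[C@H](C)C=C | intermediate
10 | (2S,3R)-2-[(2S)-2-methylbut-3-en-1-yl]pent-4-yne-1,3-diol | C#C[C@H](O)[C@H](CO)C[C@H](C)C=C | intermediate
11 | (3R,4S)-4-[(2S)-2-methylbut-3-en-1-yl]-5-[(triisopropylsilyl)oxy]pent-1-yn-3-ol | C#C[C@H](O)[C@H](CO[Si](C(C)C)(C(C)C)C(C)C)C[C@H](C)C=C | intermediate
12 | (1R,4S,6S)-2-ethenyl-4-methyl-6-{[(triisopropylsilyl)oxy]methyl}cyclohex-2-en-1-ol | C=CC1=C[C@@H](C)C[C@@H](CO[Si](C(C)C)(C(C)C)C(C)C)[C@H]1O | intermediate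
13 | (E)-but-2-en-1-ol | C/C=C/CO | starting material
14 | (E)-but-2-en-1-yl methyl carbonate | C/C=C/COC(=O)OC | intermediate
15 | dimethyl propanedioate (dimethyl malonate) | COC(=O)CC(=O)OC | starting material
16 | dimethyl 2-[(2R)-but-3-en-2-yl]propanedioate | C=C[C@@H](C)C(C(=O)OC)C(=O)OC | intermediate
17 | 2-[(2R)-but-3-en-2-yl]propanedioic acid | C=C[C@@H](C)C(C(=O)O)C(=O)O | intermediate
18 | (S)-3-methylpent-4-enoic acid | C=C[C@@H](C)CC(=O)O | intermediate
19 | (1R,4S,6S)-2-ethenyl-4-methyl-6-{[(triisopropylsilyl)oxy]methyl}cyclohex-2-en-1-yl (3S)-3-methylpent-4-enoate | C=C[C@@H](C)CC(=O)O[C@H]1C(C=C)=C[C@@H](C)C[C@H]1CO[Si](C(C)C)(C(C)C)C(C)C | intermediate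
20 | trimethylsilyl ketene acetal of 19 (ketene acetal geometry not defined) | C=C[C@@H](C)C=C(O[Si](C)(C)C)O[C@H]1C(C=C)=C[C@@H](C)C[C@H]1CO[Si](C(C)C)(C(C)C)C(C)C | intermediate
21 | (3R)-2-[(1R,4R,6S)-2-ethenyl-6-methyl-4-{[(triisopropylsilyl)oxy]methyl}cyclohex-2-en-1-yl]-3-methylpent-4-enoic acid (both C2 epimers) | C=C[C@@H](C)C(C(=O)O)[C@H]1[C@@H](C)C[C@@H](CO[Si](C(C)C)(C(C)C)C(C)C)C=C1C=C | intermediate
22 | methyl (3R)-2-[(1R,4R,6S)-2-ethenyl-6-methyl-4-{[(triisopropylsilyl)oxy]methyl}cyclohex-2-en-1-yl]-3-methylpent-4-enoate (both C2 epimers) | C=C[C@@H](C)C(C(=O)OC)[C@H]1[C@@H](C)C[C@@H](CO[Si](C(C)C)(C(C)C)C(C)C)C=C1C=C | intermediate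
23 | methyl (2R,6R,8S,8aR)-2,8-dimethyl-6-{[(triisopropylsilyl)oxy]methyl}-1,2,6,7,8,8a-hexahydronaphthalene-1-carboxylate (both C1 epimers) | COC(=O)C1[C@H]2[C@@H](C)C[C@@H](CO[Si](C(C)C)(C(C)C)C(C)C)C=C2C=C[C@H]1C | intermediate
24 | methyl (1S,2R,6R,8S,8aR)-2,8-dimethyl-6-{[(triisopropylsilyl)oxy]methyl}-1,2,6,7,8,8a-hexahydronaphthalene-1-carboxylate | COC(=O)[C@@H]1[C@H]2[C@@H](C)C[C@@H](CO[Si](C(C)C)(C(C)C)C(C)C)C=C2C=C[C@H]1C | intermediate
25 | (1S,2R,6R,8S,8aR)-2,8-dimethyl-6-{[(triisopropylsilyl)oxy]methyl}-1,2,6,7,8,8a-hexahydronaphthalene-1-carboxylic acid | OC(=O)[C@@H]1[C@H]2[C@@H](C)C[C@@H](CO[Si](C(C)C)(C(C)C)C(C)C)C=C2C=C[C@H]1C | intermediate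
26 | (1S,2R,4aR,5R,6S,8S,8aR)-4a-hydroxy-5-iodo-2,8-dimethyl-6-{[(triisopropylsilyl)oxy]methyl}-1,2,4a,5,6,7,8,8a-octahydronaphthalene-1-carboxylic acid 1,4a-lactone | O=C3[C@@H]1[C@H]2[C@@H](C)C[C@@H](CO[Si](C(C)C)(C(C)C)C(C)C)[C@@H](I)[C@@]2(O3)C=C[C@H]1C | intermediate
27 | (1S,2R,4aR,6R,8S,8aR)-4a-hydroxy-2,8-dimethyl-6-{[(triisopropylsilyl)oxy]methyl}-1,2,4a,5,6,7,8,8a-octahydronaphthalene-1-carboxylic acid 1,4a-lactone | O=C3[C@@H]1[C@H]2[C@@H](C)C[C@@H](CO[Si](C(C)C)(C(C)C)C(C)C)C[C@@]2(O3)C=C[C@H]1C | intermediate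
28 | (1S,2R,4aR,6R,8S,8aR)-4a-hydroxy-2,8-dimethyl-6-{[(triisopropylsilyl)oxy]methyl}-1,2,4a,5,6,7,8,8a-octahydronaphthalene-1-carbaldehyde as its cyclic 1,4a-hemiacetal (both anomers) | OC3[C@@H]1[C@H]2[C@@H](C)C[C@@H](CO[Si](C(C)C)(C(C)C)C(C)C)C[C@@]2(O3)C=C[C@H]1C | intermediate
29 | (E)-oct-2-en-1-ol | CCCCC/C=C/CO | starting material
30 | methyl (E)-oct-2-en-1-yl carbonate | CCCCC/C=C/COC(=O)OC | intermediate
31 | dimethyl 2-[(3S)-oct-1-en-3-yl]propanedioate | C=C[C@H](CCCCC)C(C(=O)OC)C(=O)OC | intermediate
32 | 2-iodoacetamide | NC(=O)CI | starting material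
33 | dimethyl 2-(2-amino-2-oxoethyl)-2-[(3S)-oct-1-en-3-yl]propanedioate | C=C[C@H](CCCCC)C(CC(N)=O)(C(=O)OC)C(=O)OC | intermediate
34 | methyl 3-[(3S)-oct-1-en-3-yl]-2,5-dioxopyrrolidine-3-carboxylate (both C3 epimers) | C=C[C@H](CCCCC)C1(C(=O)OC)CC(=O)NC1=O | intermediate
35 | 3-[(3S)-oct-1-en-3-yl]pyrrolidine-2,5-dione (both C3 epimers) | C=C[C@H](CCCCC)C1CC(=O)NC1=O | intermediate
36 | 3-{hydroxy[(1S,2R,4aR,6R,8S,8aR)-4a-hydroxy-2,8-dimethyl-6-{[(triisopropylsilyl)oxy]methyl}-1,2,4a,5,6,7,8,8a-octahydronaphthalen-1-yl]methyl}-4-[(3S)-oct-1-en-3-yl]pyrrolidine-2,5-dione (mixture at the carbinol and both imide ring carbons) | C=C[C@H](CCCCC)C1C(C(O)[C@@H]2[C@H]3[C@@H](C)C[C@@H](CO[Si](C(C)C)(C(C)C)C(C)C)C[C@@]3(O)C=C[C@H]2C)C(=O)NC1=O | intermediate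
37 | 3-{hydroxy[(1S,2R,4aR,6R,8S,8aR)-4a-hydroxy-6-(hydroxymethyl)-2,8-dimethyl-1,2,4a,5,6,7,8,8a-octahydronaphthalen-1-yl]methyl}-4-[(3S)-oct-1-en-3-yl]pyrrolidine-2,5-dione (same mixture) | C=C[C@H](CCCCC)C1C(C(O)[C@@H]2[C@H]3[C@@H](C)C[C@@H](CO)C[C@@]3(O)C=C[C@H]2C)C(=O)NC1=O | intermediate
38 | (1S,2R,4aR,6R,8S,8aR)-1-({2,5-dioxo-4-[(3S)-oct-1-en-3-yl]pyrrolidin-3-yl}carbonyl)-4a-hydroxy-2,8-dimethyl-1,2,4a,5,6,7,8,8a-octahydronaphthalene-6-carbaldehyde (mixture at both imide ring carbons) | C=C[C@H](CCCCC)C1C(C(=O)[C@@H]2[C@H]3[C@@H](C)C[C@@H](C=O)C[C@@]3(O)C=C[C@H]2C)C(=O)NC1=O | intermediate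
39 | (1S,2R,4aR,6R,8S,8aR)-1-({2,5-dioxo-4-[(3S)-oct-1-en-3-yl]pyrrolidin-3-yl}carbonyl)-4a-hydroxy-2,8-dimethyl-1,2,4a,5,6,7,8,8a-octahydronaphthalene-6-carboxylic acid (mixture at both imide ring carbons) | C=C[C@H](CCCCC)C1C(C(=O)[C@@H]2[C@H]3[C@@H](C)C[C@@H](C(=O)O)C[C@@]3(O)C=C[C@H]2C)C(=O)NC1=O | intermediate
40 | (1S,2R,4aR,6R,8S,8aR)-1-({2,5-dioxo-4-[(3S)-oct-1-en-3-yl]-3-(phenylselanyl)pyrrolidin-3-yl}carbonyl)-4a-hydroxy-2,8-dimethyl-1,2,4a,5,6,7,8,8a-octahydronaphthalene-6-carboxylic acid | C=C[C@H](CCCCC)C1C([Se]c2ccccc2)(C(=O)[C@@H]3[C@H]4[C@@H](C)C[C@@H](C(=O)O)C[C@@]4(O)C=C[C@H]3C)C(=O)NC1=O | intermediate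
41 | (1S,2R,4aR,6R,8S,8aR)-1-({2,5-dioxo-4-[(3S)-oct-1-en-3-yl]-2,5-dihydro-1H-pyrrol-3-yl}carbonyl)-4a-hydroxy-2,8-dimethyl-1,2,4a,5,6,7,8,8a-octahydronaphthalene-6-carboxylic acid | C=C[C@H](CCCCC)C1=C(C(=O)[C@@H]2[C@H]3[C@@H](C)C[C@@H](C(=O)O)C[C@@]3(O)C=C[C@H]2C)C(=O)NC1=O | target

## Step count and least certain steps

Total step count: 25. Longest linear sequence: 18 steps (steps 1 to 6, 10 to 16, 21 to 25).

**Step 14 (key step).** The most likely failure is a slow or diverted ring closure. In the ground state of 25, ring A is an envelope with C1 below the diene plane and the β-carboxyl pseudo-equatorial, while the β-lobe at C4a is flanked by the pseudo-axial H8a. The closure therefore needs a ring A flip that becomes possible only as C4a pyramidalises. It also gives a strained product, because a chair ring B would place C4, the C6 silyloxymethyl group and the C8 methyl syn-axial. The allyl cation may thus be captured at C3 (1,4-lactonisation), be intercepted by traces of water, or simply revert.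

**Step 21.** The aldehyde is hindered, α-branched and largely masked, and the nucleophile is a dianion. The likely failures are enolisation of the aldehyde in place of addition, retro-aldol on warming, or poor solubility of the dilithio imide.

Fallback: a base-poor, catalytic union. Succinimide 35 is converted (LiN(iPr)2, PhSeCl; H2O2) through 3-[(3S)-oct-1-en-3-yl]-4-(phenylselanyl)pyrrolidine-2,5-dione F1 into 3-[(3S)-oct-1-en-3-yl]-1H-pyrrole-2,5-dione F2. A Stetter reaction of 28 with F2 (3-benzyl-5-(2-hydroxyethyl)-4-methylthiazolium chloride, Et3N, dioxane, 70 °C) should give (1S,2R,4aR,6R,8S,8aR)-configured 3-{[4a-hydroxy-2,8-dimethyl-6-{[(triisopropylsilyl)oxy]methyl}-1,2,4a,5,6,7,8,8a-octahydronaphthalen-1-yl]carbonyl}-4-[(3S)-oct-1-en-3-yl]pyrrolidine-2,5-dione F3. HF·pyridine gives the 6-hydroxymethyl keto imide F4, and Dess–Martin oxidation of F4 rejoins the route at 38. The price is the exposure of the base-labile stereocentre of F2 to the amine.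

**Step 13.** The risk is incomplete equilibration at the hindered C1 or sluggish hydrolysis of the flanked ester, with slow loss of the silyl ether on prolonged heating.

Fallback: equilibrate at the aldehyde level. Ester mixture 23 is reduced with iBu2AlH at −78 °C to (2R,6R,8S,8aR)-2,8-dimethyl-6-{[(triisopropylsilyl)oxy]methyl}-1,2,6,7,8,8a-hexahydronaphthalene-1-carbaldehyde F5 (both C1 epimers). DBU in CH2Cl2 equilibrates the far more acidic aldehyde α-centre to the (1S)-aldehyde F6, and Pinnick oxidation of F6 gives 25.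

**Step 25.** PhSeCl may add to the C3=C4 or vinyl alkene in competition with the enol, and the seleninic peracid formed during oxidation may epoxidise an alkene or isomerise the product.

Fallback: hydride abstraction in place of selenium chemistry. 39 is dehydrogenated with 2,3-dichloro-5,6-dicyano-1,4-benzoquinone in dioxane at rt, through the enol of the keto imide, and gives 41 directly (no new compound, F0).

## Further compounds

F1 | step 21 | 3-[(3S)-oct-1-en-3-yl]-4-(phenylselanyl)pyrrolidine-2,5-dione | C=C[C@H](CCCCC)C1C([Se]c2ccccc2)C(=O)NC1=O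
F2 | step 21 | 3-[(3S)-oct-1-en-3-yl]-1H-pyrrole-2,5-dione | C=C[C@H](CCCCC)C1=CC(=O)NC1=O
F3 | step 21 | 3-{[(1S,2R,4aR,6R,8S,8aR)-4a-hydroxy-2,8-dimethyl-6-{[(triisopropylsilyl)oxy]methyl}-1,2,4a,5,6,7,8,8a-octahydronaphthalen-1-yl]carbonyl}-4-[(3S)-oct-1-en-3-yl]pyrrolidine-2,5-dione | C=C[C@H](CCCCC)C1C(C(=O)[C@@H]2[C@H]3[C@@H](C)C[C@@H](CO[Si](C(C)C)(C(C)C)C(C)C)C[C@@]3(O)C=C[C@H]2C)C(=O)NC1=O
F4 | step 21 | 3-{[(1S,2R,4aR,6R,8S,8aR)-4a-hydroxy-6-(hydroxymethyl)-2,8-dimethyl-1,2,4a,5,6,7,8,8a-octahydronaphthalen-1-yl]carbonyl}-4-[(3S)-oct-1-en-3-yl]pyrrolidine-2,5-dione | C=C[C@H](CCCCC)C1C(C(=O)[C@@H]2[C@H]3[C@@H](C)C[C@@H](CO)C[C@@]3(O)C=C[C@H]2C)C(=O)NC1=O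
F5 | step 13 | (2R,6R,8S,8aR)-2,8-dimethyl-6-{[(triisopropylsilyl)oxy]methyl}-1,2,6,7,8,8a-hexahydronaphthalene-1-carbaldehyde (both C1 epimers) | O=CC1[C@H]2[C@@H](C)C[C@@H](CO[Si](C(C)C)(C(C)C)C(C)C)C=C2C=C[C@H]1C
F6 | step 13 | (1S,2R,6R,8S,8aR)-2,8-dimethyl-6-{[(triisopropylsilyl)oxy]methyl}-1,2,6,7,8,8a-hexahydronaphthalene-1-carbaldehyde | O=C[C@@H]1[C@H]2[C@@H](C)C[C@@H](CO[Si](C(C)C)(C(C)C)C(C)C)C=C2C=C[C@H]1C
F0 | step 25 | none | none
A1 | alternative 1 | 6-tert-butyl 1,1-dimethyl (2R,4aR,6R,8S,8aR)-4a-hydroxy-2,8-dimethyl-4a,5,6,7,8,8a-hexahydronaphthalene-1,1,6(2H)-tricarboxylate | COC(=O)C1(C(=O)OC)[C@H]2[C@@H](C)C[C@@H](C(=O)OC(C)(C)C)C[C@@]2(O)C=C[C@H]1C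
A2 | alternative 1 | dimethyl 2-bromo-2-[(2R,3Z)-4-(5-tert-butoxycarbonyl-1-hydroxy-3-methylcyclohex-2-en-1-yl)but-3-en-2-yl]propanedioate | COC(=O)C(Br)(C(=O)OC)[C@H](C)/C=C\[C@]1(O)C[C@H](C(=O)OC(C)(C)C)CC(C)=C1
A3 | alternative 2 | ethyl (1S,2R,4aR,8S,8aR)-4a-hydroxy-2,8-dimethyl-6-oxo-1,2,4a,5,6,7,8,8a-octahydronaphthalene-1-carboxylate | CCOC(=O)[C@@H]1[C@H]2[C@@H](C)CC(=O)C[C@@]2(O)C=C[C@H]1C
A4 | alternative 2 | ethyl 2-methyl-5-oxocyclohex-3-ene-1-carboxylate (trans, configured as C1 and C2 of the target) | CCOC(=O)[C@@H]1CC(=O)C=C[C@H]1C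
A5 | alternative 2 | (E)-pent-3-en-2-one | C/C=C/C(C)=O
A6 | alternative 3 | tert-butyl ester and C4a triethylsilyl ether of 41 | C=C[C@H](CCCCC)C1=C(C(=O)[C@@H]2[C@H]3[C@@H](C)C[C@@H](C(=O)OC(C)(C)C)C[C@@]3(O[Si](CC)(CC)CC)C=C[C@H]2C)C(=O)NC1=O
A7 | alternative 3 | tert-butyl (1S,2R,4aR,6R,8S,8aR)-2,8-dimethyl-1-[(4S)-4-pentylhex-5-en-2-ynoyl]-4a-[(triethylsilyl)oxy]-1,2,4a,5,6,7,8,8a-octahydronaphthalene-6-carboxylate | C=C[C@H](CCCCC)C#CC(=O)[C@@H]1[C@H]2[C@@H](C)C[C@@H](C(=O)OC(C)(C)C)C[C@@]2(O[Si](CC)(CC)CC)C=C[C@H]1C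
A8 | alternative 3 | trimethylsilyl isocyanate | C[Si](C)(C)N=C=O
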